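**Retrosynthetic overview**

1. Labels: ring O1, C2(=O), C3, C4, C5, C6 [C(CH3)OH], C7 [CH–O]; chain on C7 = C1′–C5′. The C5′ acetate goes on last; before it the oxepinone (the only ring of the target) is closed at C3=C4 by intramolecular Horner–Wadsworth–Emmons olefination of a C7–O phosphonoacetate onto a C4 aldehyde.
2. The C7 carbinol comes from chelation-controlled reduction of a C7 ketone next to the C6 tertiary alcohol.
3. Key bond C1′–C2′ and the E-C3′=C4′ alkene come from a Claisen [3,3] rearrangement of an allyl vinyl ether, made by methylenating the ester between the C6/C7 hydroxy acid and an isopropenyl carbinol.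
4. C6 comes from (S)-lactic acid through its pivalaldehyde acetal (enolate allylation with retention, allyl then cut to the C5–C4 acetal); the C3 arm comes from an alkylated phosphonoacetic acid.
5. Ring order: the temporary dioxolanone first (made in step 1, opened in step 5), the seven-membered lactone last (step 11).

Assumption: the isopropenyl carbinol and the phosphono acid are used as racemates; their extra stereocentres are erased later (Claisen step, olefination), so the compounds in between are epimer mixtures at those carbons only.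

**Route**

Step 1
Reactants: 1 (S)-lactic acid; 2 pivalaldehyde
Product: 3 (2S,5S)-2-tert-butyl-5-methyl-1,3-dioxolan-4-one
Conditions: TsOH·H2O (cat.), H2SO4 (cat.), pentane, reflux, Dean–Stark; crystallise from pentane/Et2O at −78 °C
Reagents that add atoms: none
Why: Acid-catalysed acetalisation (Seebach dioxolanone) keeps the lactic acid centre, which steers the new acetal centre to the cis (2S) isomer, obtained pure by crystallisation.

Step 2
Reactants: 3 (2S,5S)-2-tert-butyl-5-methyl-1,3-dioxolan-4-one; 4 allyl bromide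
Product: 6 (2S,5R)-5-allyl-2-tert-butyl-5-methyl-1,3-dioxolan-4-one, via lithium enolate 5 (not isolated)
Conditions: LiN(iPr)2, THF, −78 °C; then allyl bromide, −78 → −30 °C
Reagents that add atoms: none
Why: Enolate alkylation in which the tert-butyl group blocks one face, so the allyl group enters trans to it and the quaternary centre (future C6, R) forms with net retention.

Step 3
Reactants: 6 (2S,5R)-5-allyl-2-tert-butyl-5-methyl-1,3-dioxolan-4-one
Product: 9 (2S,5R)-2-tert-butyl-5-(2,2-dimethoxyethyl)-5-methyl-1,3-dioxolan-4-one, via ozonide 7 (not isolated), via aldehyde 8 (not isolated)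
Conditions: O3, CH2Cl2, −78 °C; Me2S, −78 °C → rt; then HC(OMe)3, MeOH, PPTS (cat.), rt
Reagents that add atoms: trimethyl orthoformate, COC(OC)OC
Why: Ozonolysis of the only alkene with reductive work-up, then acetalisation, masks the future C4 aldehyde before any other alkene is present; no stereocentre is touched.

Step 4
Reactants: 10 isopropenylmagnesium bromide CH2=C(CH3)MgBr; 11 (tert-butyldimethylsilyloxy)acetaldehyde
Product: 12 rac-1-[(tert-butyldimethylsilyl)oxy]-3-methylbut-3-en-2-ol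
Conditions: THF, −78 → 0 °C; aq. NH4Cl
Reagents that add atoms: none
Why: Grignard 1,2-addition to an aldehyde; the carbinol centre is left racemic because step 6 destroys it.

Step 5
Reactants: 9 (2S,5R)-2-tert-butyl-5-(2,2-dimethoxyethyl)-5-methyl-1,3-dioxolan-4-one; 12 rac-1-[(tert-butyldimethylsilyl)oxy]-3-methylbut-3-en-2-ol
Product: 14 1-[(tert-butyldimethylsilyl)oxy]-3-methylbut-3-en-2-yl (2R)-2-hydroxy-4,4-dimethoxy-2-methylbutanoate, via lithium alkoxide 13 (not isolated)
Conditions: 12, n-BuLi, THF, −78 °C; add 9, −78 → 20 °C; aq. NH4Cl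
Reagents that add atoms: none
Why: Alkoxide transesterification of the activated acylal carbonyl opens the ring and releases pivalaldehyde; no bond to the quaternary centre is broken.

Step 6
Reactants: 14 1-[(tert-butyldimethylsilyl)oxy]-3-methylbut-3-en-2-yl (2R)-2-hydroxy-4,4-dimethoxy-2-methylbutanoate
Product: 18 (3R,7E)-9-[(tert-butyldimethylsilyl)oxy]-3-hydroxy-1,1-dimethoxy-3,7-dimethylnon-7-en-4-one, via trimethylsilyl ether 15 (not isolated), via allyl vinyl ether 16 (not isolated), via silyloxy ketone 17 (not isolated)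
Conditions: (Me3Si)2NH, Me3SiCl (cat.), toluene, 60 °C, evaporate; Cp2Ti(μ-Cl)(μ-CH2)AlMe2, pyridine (cat.), THF/toluene, −40 °C → rt, aq. NaOH, filter through basic Al2O3; toluene, 130 °C (sealed tube); then K2CO3 (cat.), MeOH, rt
Reagents that add atoms: Tebbe reagent Cp2Ti(μ-Cl)(μ-CH2)AlMe2, C[Al-]1(C)C[Ti](C2C=CC=C2)(C2C=CC=C2)[Cl+]1
Why: Ester methylenation gives an allyl vinyl ether whose Claisen [3,3]-sigmatropic rearrangement, through a chair with CH2OTBS equatorial, forms the C1′–C2′ bond and the E-trisubstituted alkene; the temporary silyl ether protects the tertiary alcohol from the titanium reagent and the heat.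

Step 7
Reactants: 18 (3R,7E)-9-[(tert-butyldimethylsilyl)oxy]-3-hydroxy-1,1-dimethoxy-3,7-dimethylnon-7-en-4-one
Product: 19 (3R,4S,7E)-9-[(tert-butyldimethylsilyl)oxy]-1,1-dimethoxy-3,7-dimethylnon-7-ene-3,4-diol
Conditions: Zn(BH4)2, Et2O, −20 → 0 °C; cold aq. NH4Cl; chromatography on Et3N-buffered silica
Reagents that add atoms: none
Why: Chelation-controlled (Cram cyclic model) reduction: zinc bridges the ketone and the tertiary hydroxyl, and hydride enters from the face carrying CH3 rather than the CH2CH(OMe)2 arm, so the lactic-acid-derived centre sets the new carbinol (future C7, S) anti to it.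

Step 8
Reactants: 20 diethylphosphonoacetic acid; 21 5-bromo-2-methylpent-2-ene
Product: 23 rac-2-(diethoxyphosphoryl)-6-methylhept-5-enoic acid, via dilithium dianion 22 (not isolated)
Conditions: LiN(iPr)2 (2.2 equiv), THF, −78 → 0 °C; then 21, 0 °C → rt; aq. HCl
Reagents that add atoms: none
Why: SN2 C-alkylation of the phosphonoacetic acid dianion by the primary bromide; the α-centre is racemic and disappears in step 11.

Step 9
Reactants: 19 (3R,4S,7E)-9-[(tert-butyldimethylsilyl)oxy]-1,1-dimethoxy-3,7-dimethylnon-7-ene-3,4-diol; 23 rac-2-(diethoxyphosphoryl)-6-methylhept-5-enoic acid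
Product: 24 (3R,4S,7E)-9-[(tert-butyldimethylsilyl)oxy]-3-hydroxy-1,1-dimethoxy-3,7-dimethylnon-7-en-4-yl 2-(diethoxyphosphoryl)-6-methylhept-5-enoate
Conditions: DCC, DMAP (cat.), CH2Cl2, 0 °C → rt
Reagents that add atoms: none
Why: Steglich esterification acylates only the secondary hydroxyl (the tertiary one is too hindered) and breaks only the O–H bond, so the configuration is retained.

Step 10
Reactants: 24 (3R,4S,7E)-9-[(tert-butyldimethylsilyl)oxy]-3-hydroxy-1,1-dimethoxy-3,7-dimethylnon-7-en-4-yl 2-(diethoxyphosphoryl)-6-methylhept-5-enoate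
Product: 25 (3R,4S,7E)-3,9-dihydroxy-3,7-dimethyl-1-oxonon-7-en-4-yl 2-(diethoxyphosphoryl)-6-methylhept-5-enoate
Conditions: AcOH/THF/H2O (3:1:1), rt → 35 °C
Reagents that add atoms: water, O
Why: Mild acid hydrolysis cleaves the dimethyl acetal and the primary silyl ether while sparing the β-hydroxy aldehyde, the phosphonate ester and the alkenes.

Step 11
Reactants: 25 (3R,4S,7E)-3,9-dihydroxy-3,7-dimethyl-1-oxonon-7-en-4-yl 2-(diethoxyphosphoryl)-6-methylhept-5-enoate
Product: 26 (6R,7S)-6-hydroxy-7-[(3E)-5-hydroxy-3-methylpent-3-en-1-yl]-6-methyl-3-(4-methylpent-3-en-1-yl)-6,7-dihydrooxepin-2(5H)-one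
Conditions: slow addition to LiCl, DBU, MeCN, rt (final 0.002 M); quench with pH 7 buffer
Reagents that add atoms: none
Why: Intramolecular Horner–Wadsworth–Emmons olefination (Masamune–Roush conditions, high dilution) closes the seven-membered lactone, and the ring forces the cis C3=C4 geometry.

Step 12
Reactants: 26 (6R,7S)-6-hydroxy-7-[(3E)-5-hydroxy-3-methylpent-3-en-1-yl]-6-methyl-3-(4-methylpent-3-en-1-yl)-6,7-dihydrooxepin-2(5H)-one
Product: 27 (2E)-5-[(2S,3R)-3-hydroxy-3-methyl-6-(4-methylpent-3-en-1-yl)-7-oxo-2,3,4,7-tetrahydrooxepin-2-yl]-3-methylpent-2-en-1-yl acetate (target)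
Conditions: Ac2O, pyridine, CH2Cl2, 0 °C
Reagents that add atoms: acetic anhydride, CC(=O)OC(C)=O
Why: Acylation without DMAP acetylates the primary allylic alcohol and leaves the tertiary alcohol and the lactone untouched.

**Compound list**

1 | (S)-lactic acid | C[C@H](O)C(=O)O | starting material
2 | pivalaldehyde | CC(C)(C)C=O | starting material
3 | (2S,5S)-2-tert-butyl-5-methyl-1,3-dioxolan-4-one | C[C@@H]1O[C@H](C(C)(C)C)OC1=O | intermediate
4 | allyl bromide | C=CCBr | starting material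
5 | lithium (2S)-2-tert-butyl-5-methyl-1,3-dioxol-4-olate (enolate of 3) | CC1=C([O-])O[C@@H](C(C)(C)C)O1.[Li+] | intermediate (not isolated)
6 | (2S,5R)-5-allyl-2-tert-butyl-5-methyl-1,3-dioxolan-4-one | C=CC[C@@]1(C)O[C@H](C(C)(C)C)OC1=O | intermediate
7 | (2S,5R)-2-tert-butyl-5-methyl-5-[(1,2,4-trioxolan-3-yl)methyl]-1,3-dioxolan-4-one (ozonide, mixture at the trioxolane carbon) | C1OC(OO1)C[C@@]2(C)O[C@H](C(C)(C)C)OC2=O | intermediate (not isolated)
8 | 2-[(2S,4R)-2-tert-butyl-4-methyl-5-oxo-1,3-dioxolan-4-yl]acetaldehyde | O=CC[C@@]1(C)O[C@H](C(C)(C)C)OC1=O | intermediate (not isolated)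
9 | (2S,5R)-2-tert-butyl-5-(2,2-dimethoxyethyl)-5-methyl-1,3-dioxolan-4-one | COC(OC)C[C@@]1(C)O[C@H](C(C)(C)C)OC1=O | intermediate
10 | isopropenylmagnesium bromide CH2=C(CH3)MgBr | CC(=C)[Mg]Br | starting material
11 | (tert-butyldimethylsilyloxy)acetaldehyde | CC(C)(C)[Si](C)(C)OCC=O | starting material
12 | rac-1-[(tert-butyldimethylsilyl)oxy]-3-methylbut-3-en-2-ol | CC(=C)C(O)CO[Si](C)(C)C(C)(C)C | intermediate
13 | lithium 1-[(tert-butyldimethylsilyl)oxy]-3-methylbut-3-en-2-olate | CC(=C)C([O-])CO[Si](C)(C)C(C)(C)C.[Li+] | intermediate (not isolated)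
14 | 1-[(tert-butyldimethylsilyl)oxy]-3-methylbut-3-en-2-yl (2R)-2-hydroxy-4,4-dimethoxy-2-methylbutanoate (1:1 epimers at the allylic carbinol carbon) | COC(OC)C[C@@](C)(O)C(=O)OC(CO[Si](C)(C)C(C)(C)C)C(C)=C | intermediate
15 | 1-[(tert-butyldimethylsilyl)oxy]-3-methylbut-3-en-2-yl (2R)-4,4-dimethoxy-2-methyl-2-[(trimethylsilyl)oxy]butanoate | COC(OC)C[C@@](C)(O[Si](C)(C)C)C(=O)OC(CO[Si](C)(C)C(C)(C)C)C(C)=C | intermediate (not isolated)
16 | tert-butyl{[2-({(3R)-5,5-dimethoxy-3-methyl-3-[(trimethylsilyl)oxy]pent-1-en-2-yl}oxy)-3-methylbut-3-en-1-yl]oxy}dimethylsilane (allyl vinyl ether) | COC(OC)C[C@@](C)(O[Si](C)(C)C)C(=C)OC(CO[Si](C)(C)C(C)(C)C)C(C)=C | intermediate (not isolated)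
17 | (3R,7E)-9-[(tert-butyldimethylsilyl)oxy]-1,1-dimethoxy-3,7-dimethyl-3-[(trimethylsilyl)oxy]non-7-en-4-one | COC(OC)C[C@@](C)(O[Si](C)(C)C)C(=O)CC/C(C)=C/CO[Si](C)(C)C(C)(C)C | intermediate (not isolated)
18 | (3R,7E)-9-[(tert-butyldimethylsilyl)oxy]-3-hydroxy-1,1-dimethoxy-3,7-dimethylnon-7-en-4-one | COC(OC)C[C@@](C)(O)C(=O)CC/C(C)=C/CO[Si](C)(C)C(C)(C)C | intermediate
19 | (3R,4S,7E)-9-[(tert-butyldimethylsilyl)oxy]-1,1-dimethoxy-3,7-dimethylnon-7-ene-3,4-diol | COC(OC)C[C@@](C)(O)[C@@H](O)CC/C(C)=C/CO[Si](C)(C)C(C)(C)C | intermediate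
20 | diethylphosphonoacetic acid | CCOP(=O)(OCC)CC(=O)O | starting material
21 | 5-bromo-2-methylpent-2-ene | CC(C)=CCCBr | starting material
22 | dilithium dianion of diethylphosphonoacetic acid | CCOP(=O)(OCC)[CH-]C(=O)[O-].[Li+].[Li+] | intermediate (not isolated)
23 | rac-2-(diethoxyphosphoryl)-6-methylhept-5-enoic acid | CCOP(=O)(OCC)C(CCC=C(C)C)C(=O)O | intermediate
24 | (3R,4S,7E)-9-[(tert-butyldimethylsilyl)oxy]-3-hydroxy-1,1-dimethoxy-3,7-dimethylnon-7-en-4-yl 2-(diethoxyphosphoryl)-6-methylhept-5-enoate (epimers at the phosphonate carbon) | COC(OC)C[C@@](C)(O)[C@@H](OC(=O)C(CCC=C(C)C)P(=O)(OCC)OCC)CC/C(C)=C/CO[Si](C)(C)C(C)(C)C | intermediate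
25 | (3R,4S,7E)-3,9-dihydroxy-3,7-dimethyl-1-oxonon-7-en-4-yl 2-(diethoxyphosphoryl)-6-methylhept-5-enoate | O=CC[C@@](C)(O)[C@@H](OC(=O)C(CCC=C(C)C)P(=O)(OCC)OCC)CC/C(C)=C/CO | intermediate
26 | (6R,7S)-6-hydroxy-7-[(3E)-5-hydroxy-3-methylpent-3-en-1-yl]-6-methyl-3-(4-methylpent-3-en-1-yl)-6,7-dihydrooxepin-2(5H)-one | OC/C=C(\C)CC[C@@H]1OC(=O)C(CCC=C(C)C)=CC[C@@]1(C)O | intermediate
27 | (2E)-5-[(2S,3R)-3-hydroxy-3-methyl-6-(4-methylpent-3-en-1-yl)-7-oxo-2,3,4,7-tetrahydrooxepin-2-yl]-3-methylpent-2-en-1-yl acetate | CC(=O)OC/C=C(\C)CC[C@@H]1OC(=O)C(CCC=C(C)C)=CC[C@@]1(C)O | target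

**Step count and risks**

Total steps: 12. Longest linear sequence: 10 (steps 1, 2, 3, 5, 6, 7, 9, 10, 11, 12).

Steps most likely to fail:

Step 7 (weakest point). The zinc chelate has to tell CH3 from a CH2 arm on a quaternary carbon, so the diastereomer ratio may be modest. Fallback: use the wrong epimer by inversion. Setting out from 18, the unwanted epimer (3R,4R,7E)-9-[(tert-butyldimethylsilyl)oxy]-1,1-dimethoxy-3,7-dimethylnon-7-ene-3,4-diol F3 is separated from 19. With 1,1′-sulfonyldiimidazole and NaH it gives the cyclic sulfate (4R,5R)-5-{(3E)-5-[(tert-butyldimethylsilyl)oxy]-3-methylpent-3-en-1-yl}-4-(2,2-dimethoxyethyl)-4-methyl-1,3,2-dioxathiolane 2,2-dioxide F4. The cesium salt of 23 (Cs2CO3, DMF) opens it at the secondary carbon by SN2 with inversion to give the cesium sulfate monoester of the C4-acylated diol F5. Dilute H2SO4 in wet THF then removes sulfate, acetal and silyl ether, and the route is rejoined at 25.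

Step 6. Methylenation of a hindered ester of a secondary alcohol, a labile enol ether and a hot rearrangement are telescoped. Fallback: build the vinyl ether from the other side. Setting out from 9, NaOMe in MeOH gives methyl (2R)-2-hydroxy-4,4-dimethoxy-2-methylbutanoate F1. Silylation and methylenation of this unhindered methyl ester give trimethyl{[(3R)-2,5,5-trimethoxy-3-methylpent-1-en-3-yl]oxy}silane F2. Heating F2 with alcohol 12 and a trace of propionic acid in toluene exchanges methanol for the allylic alcohol, so the same allyl vinyl ether 16 forms and rearranges; the route is rejoined at 17.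

Step 11. Ring closure to a seven-membered lactone can give oligomers, and the β-hydroxy aldehyde is base-sensitive. Fallback: make C3=C4 first and close the ring by lactonisation. Setting out from 19, oxalic acid on wet silica hydrolyses only the acetal to the lactol (4R,5S)-5-{(3E)-5-[(tert-butyldimethylsilyl)oxy]-3-methylpent-3-en-1-yl}-4-methyloxolane-2,4-diol F6. Z-selective Ando olefination uses ethyl 2-[bis(2-methylphenoxy)phosphoryl]-6-methylhept-5-enoate F7, made from the commercial Ando acetate and 21 with NaH. It gives ethyl (2Z,5R,6S,9E)-11-[(tert-butyldimethylsilyl)oxy]-5,6-dihydroxy-5,9-dimethyl-2-(4-methylpent-3-en-1-yl)undeca-2,9-dienoate F8. LiOH gives the seco acid (2Z,5R,6S,9E)-11-[(tert-butyldimethylsilyl)oxy]-5,6-dihydroxy-5,9-dimethyl-2-(4-methylpent-3-en-1-yl)undeca-2,9-dienoic acid F9. Yamaguchi lactonisation (2,4,6-Cl3C6H2COCl, Et3N; DMAP, toluene, high dilution) acylates the secondary hydroxyl to give (6R,7S)-7-{(3E)-5-[(tert-butyldimethylsilyl)oxy]-3-methylpent-3-en-1-yl}-6-hydroxy-6-methyl-3-(4-methylpent-3-en-1-yl)-6,7-dihydrooxepin-2(5H)-one F10. AcOH/THF/H2O removes the silyl group and the route is rejoined at 26.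

**Further compounds**

F1 | step 6 | methyl (2R)-2-hydroxy-4,4-dimethoxy-2-methylbutanoate | COC(OC)C[C@@](C)(O)C(=O)OC
F2 | step 6 | trimethyl{[(3R)-2,5,5-trimethoxy-3-methylpent-1-en-3-yl]oxy}silane | COC(OC)C[C@@](C)(O[Si](C)(C)C)C(=C)OC
F3 | step 7 | (3R,4R,7E)-9-[(tert-butyldimethylsilyl)oxy]-1,1-dimethoxy-3,7-dimethylnon-7-ene-3,4-diol | COC(OC)C[C@@](C)(O)[C@H](O)CC/C(C)=C/CO[Si](C)(C)C(C)(C)C
F4 | step 7 | (4R,5R)-5-{(3E)-5-[(tert-butyldimethylsilyl)oxy]-3-methylpent-3-en-1-yl}-4-(2,2-dimethoxyethyl)-4-methyl-1,3,2-dioxathiolane 2,2-dioxide | COC(OC)C[C@@]1(C)OS(=O)(=O)O[C@@H]1CC/C(C)=C/CO[Si](C)(C)C(C)(C)C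
F5 | step 7 | cesium (3R,4S,7E)-9-[(tert-butyldimethylsilyl)oxy]-4-{[2-(diethoxyphosphoryl)-6-methylhept-5-enoyl]oxy}-1,1-dimethoxy-3,7-dimethylnon-7-en-3-yl sulfate | COC(OC)C[C@@](C)(OS(=O)(=O)[O-])[C@@H](OC(=O)C(CCC=C(C)C)P(=O)(OCC)OCC)CC/C(C)=C/CO[Si](C)(C)C(C)(C)C.[Cs+]
F6 | step 11 | (4R,5S)-5-{(3E)-5-[(tert-butyldimethylsilyl)oxy]-3-methylpent-3-en-1-yl}-4-methyloxolane-2,4-diol | OC1C[C@@](C)(O)[C@H](CC/C(C)=C/CO[Si](C)(C)C(C)(C)C)O1
F7 | step 11 | ethyl 2-[bis(2-methylphenoxy)phosphoryl]-6-methylhept-5-enoate | CCOC(=O)C(CCC=C(C)C)P(=O)(Oc1ccccc1C)Oc1ccccc1C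
F8 | step 11 | ethyl (2Z,5R,6S,9E)-11-[(tert-butyldimethylsilyl)oxy]-5,6-dihydroxy-5,9-dimethyl-2-(4-methylpent-3-en-1-yl)undeca-2,9-dienoate | CCOC(=O)/C(CCC=C(C)C)=C\C[C@@](C)(O)[C@@H](O)CC/C(C)=C/CO[Si](C)(C)C(C)(C)C
F9 | step 11 | (2Z,5R,6S,9E)-11-[(tert-butyldimethylsilyl)oxy]-5,6-dihydroxy-5,9-dimethyl-2-(4-methylpent-3-en-1-yl)undeca-2,9-dienoic acid | OC(=O)/C(CCC=C(C)C)=C\C[C@@](C)(O)[C@@H](O)CC/C(C)=C/CO[Si](C)(C)C(C)(C)C
F10 | step 11 | (6R,7S)-7-{(3E)-5-[(tert-butyldimethylsilyl)oxy]-3-methylpent-3-en-1-yl}-6-hydroxy-6-methyl-3-(4-methylpent-3-en-1-yl)-6,7-dihydrooxepin-2(5H)-one | CC(C)(C)[Si](C)(C)OC/C=C(\C)CC[C@@H]1OC(=O)C(CCC=C(C)C)=CC[C@@]1(C)O
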